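# Miyabenol A: convergent route through a three-component o-quinone methide [4+1] union

## Retrosynthetic overview
1. Locants: the east dihydrobenzofuran (DHB) is O1/C2/C3 on ring A, which carries the styryl group at C4. The central DHB is O1′/C2′/C3′ on ring B, the west DHB is O1″/C2″/C3″ on ring C, and ring D is the terminal resorcinol on C3″.
2. Feature used: the east and west DHBs are the same unit, (2R,3R) with a 3-(3,5-dioxygenated aryl) group and C4 as link point, so one enantiopure 4-bromo-DHB serves as both halves. C3′ is a benzhydrylic carbon ortho to O1′ on ring B, which makes it the exocyclic carbon of an o-quinone methide.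
3. Key disconnection: the central ring is cut at three bonds, C3′–C4″, C2′–C3′ and C2′–O1′. This gives the C4″-aryllithium of the west half, the ring-B O-Boc-salicylaldehyde of the east half, and a p-silyloxybenzylidene sulfonium ylide that delivers C2′ as a one-carbon unit.
4. The common bromo-DHB comes from a Rh(II) donor/donor-carbene C–H insertion, which sets C3. C2 is then epimerised from cis to trans through the p-oxybenzyl cation.
5. Ring order: outer DHB (made once, used twice), then the central DHB in the union, then the stilbene by Heck reaction, then global desilylation.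

Key step: step 12

Abbreviations: TBS = tert-butyldimethylsilyl, Boc = tert-butoxycarbonyl.
Assumption: Rh2(R-PTAD)4 is taken as the catalyst antipode that gives 3R. If the sense of induction is the opposite, Rh2(S-PTAD)4 is used and nothing else changes.
Assumption: 4-(tert-butyldimethylsilyloxy)benzaldehyde and 4-(tert-butyldimethylsilyloxy)styrene are taken as commercial.

## Route

Step 1
Reactants: 1 1-bromo-3,5-dimethoxybenzene; 2 3,5-dimethoxybenzoyl chloride
Product: 4 (2-bromo-6-hydroxy-4-methoxyphenyl)(3,5-dimethoxyphenyl)methanone, via tetramethoxy ketone 3 (not isolated)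
Conditions: AlCl3 (3 equiv), CH2Cl2, 0 °C → rt; aq. HCl
Reagents that add atoms: none
Why: Friedel–Crafts acylation should occur at C2 of 1 (para to one OMe, next to Br), and excess AlCl3 chelated between the new C=O and the flanking OMe should cleave only that ether (chelation-controlled demethylation).

Step 2
Reactants: 4; 5 4-methoxybenzyl chloride
Product: 6 {2-bromo-4-methoxy-6-[(4-methoxybenzyl)oxy]phenyl}(3,5-dimethoxyphenyl)methanone
Conditions: K2CO3, NaI (cat.), DMF, 60 °C
Reagents that add atoms: none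
Why: Williamson etherification of the only phenol installs the O–CH2–aryl unit whose CH2 becomes C2.

Step 3
Reactants: 6
Product: 7 hydrazone of 6 (E/Z mixture)
Conditions: N2H4·H2O (excess), AcOH (cat.), n-BuOH, 120 °C, sealed tube
Reagents that add atoms: hydrazine (as hydrate) NN
Why: Hydrazone condensation, in which excess reagent and heat are meant to overcome the shielding of C=O by the two ortho groups, while the electron-rich bromoarene should resist SNAr closure to an indazole.

Step 4
Reactants: 7
Product: 9 (2S,3R)-4-bromo-3-(3,5-dimethoxyphenyl)-6-methoxy-2-(4-methoxyphenyl)-2,3-dihydrobenzofuran (2,3-cis), via diaryldiazomethane 8 (not isolated)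
Conditions: MnO2, CH2Cl2, 0 °C, filtration; Rh2(R-PTAD)4 (1 mol %), CH2Cl2, 0 °C
Reagents that add atoms: none
Why: Hydrazone dehydrogenation followed by Rh(II) donor/donor-carbene 1,5-C–H insertion into the OCH2Ar group closes the five-membered ring, the chiral carboxylate catalyst sets C3 as R, and the concerted insertion should give the 2,3-cis isomer (2S).

Step 5
Reactants: 9
Product: 10 (2R,3R)-4-bromo-3-(3,5-dihydroxyphenyl)-2-(4-hydroxyphenyl)-2,3-dihydrobenzofuran-6-ol (2,3-trans)
Conditions: BBr3 (excess), CH2Cl2, −78 °C → rt; H2O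
Reagents that add atoms: none
Why: BBr3 ether cleavage removes the four methyl groups, and reversible ionisation of the benzylic C2–O1 bond (p-oxybenzyl cation/p-quinone methide) should at the same time epimerise C2 to the more stable trans isomer, while C3 stays untouched and no ring can trap the cation.

Step 6
Reactants: 10
Product: 11 tetra-TBS ether of 10 (west half)
Conditions: TBSCl (6 equiv), imidazole, DMF, rt
Reagents that add atoms: TBSCl CC(C)(C)[Si](C)(C)Cl
Why: Exhaustive phenol silylation gives groups that tolerate Br/Li exchange and leave at the end without acid.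

Step 7
Reactants: 10
Product: 12 2-[(2R,3R)-4-bromo-6-hydroxy-2-(4-hydroxyphenyl)-2,3-dihydrobenzofuran-3-yl]-4,6-dihydroxybenzaldehyde
Conditions: POCl3, DMF, MeCN, 0 °C → rt; aq. NaOAc, 50 °C
Reagents that add atoms: DMF CN(C)C=O; water O
Why: Vilsmeier–Haack formylation, since 5-alkylresorcinols react para to one OH next to the alkyl group, ring B is the only ring with two free OH groups and no bromine, and its two such positions are equivalent by rotation.

Step 8
Reactants: 12
Product: 13 2-[(2R,3R)-4-bromo-6-(TBSO)-2-(4-TBSO-phenyl)-2,3-dihydrobenzofuran-3-yl]-4-(TBSO)-6-hydroxybenzaldehyde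
Conditions: TBSCl (3.3 equiv), imidazole, CH2Cl2, 0 °C
Reagents that add atoms: TBSCl CC(C)(C)[Si](C)(C)Cl
Why: Selective silylation, because the OH ortho to CHO is held in an intramolecular hydrogen bond and should react last.

Step 9
Reactants: 13
Product: 14 tert-butyl carbonate of 13 at the OH ortho to CHO (east half)
Conditions: Boc2O, DMAP (cat.), i-Pr2NEt, THF, rt
Reagents that add atoms: Boc2O CC(C)(C)OC(=O)OC(=O)OC(C)(C)C
Why: DMAP-catalysed O-acylation of the remaining phenol installs the migrating and leaving group for the o-quinone methide cascade.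

Step 10
Reactants: 15 4-(tert-butyldimethylsilyloxy)benzaldehyde
Product: 16 [4-(tert-butyldimethylsilyloxy)phenyl]methanol
Conditions: NaBH4, THF/EtOH, 0 °C
Reagents that add atoms: none
Why: Borohydride reduction of an aryl aldehyde, which the aryl silyl ether should survive at 0 °C.

Step 11
Reactants: 16
Product: 18 1-[4-(tert-butyldimethylsilyloxy)benzyl]tetrahydrothiophenium bromide, via benzyl bromide 17 (not isolated)
Conditions: PBr3, Et2O, 0 °C; crude bromide, tetrahydrothiophene, acetone, rt
Reagents that add atoms: PBr3 BrP(Br)Br; tetrahydrothiophene C1CCSC1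
Why: Alcohol bromination followed by SN2 S-alkylation of the sulfide gives the sulfonium salt, which should precipitate.

Step 12
Reactants: 11; 14; 18
Product: 23 octa-TBS bromide of the tetramer core (2R,3R,2′S,3′S,2″R,3″R), via aryllithium 19 (not isolated), via sulfonium ylide 20 (not isolated), via lithium carbinolate 21 (not isolated), via o-quinone methide 22 (not isolated)
Conditions: 11, n-BuLi, THF, −78 °C; add 14, −78 °C; add 20 (from 18, LiHMDS, THF, −78 °C), then MgBr2·OEt2, −78 → 0 °C
Reagents that add atoms: none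
Why: Proposed new method: aryllithium 19 adds to the formyl group of 14 to give both epimers of carbinolate 21, the alkoxide takes over the Boc group of the neighbouring phenol oxygen, the phenoxide set free expels tert-butyl carbonate under MgBr2 assistance to give the planar o-quinone methide 22, ylide 20 adds with its carbon to the exocyclic C3′, and the rearomatised phenoxide O1′ displaces tetrahydrothiophene at C2′. The closest known reaction types are the anionic organometal/O-Boc-salicylaldehyde entry to o-quinone methides with capture by a second carbon nucleophile and the formal [4+1] annulation of o-quinone methides with sulfonium ylides to trans-2,3-dihydrobenzofurans, and what is new is their merger in one flask, the semi-stabilised benzylic ylide and the size of both partners. The only ring closed is the central dihydrofuran, by a 5-exo-tet O-alkylation at the p-silyloxybenzylic sulfonium carbon. C3′ is stereoconvergent, since both epimers of 21 pass through the same 22, and its configuration should be dictated by C3″: ring C has to stand perpendicular to the quinone methide plane on the carbonyl side (Z), the rotamer that turns ring D away from ring B puts C3a″/C3″ and ring D over one face, and attack on the open C5″–H face gives 3′S. C2′ follows from C3′, because the loose, cation-like substitution at the benzylic sulfonium carbon should place the two aryl groups trans (2′S). The step needs addition of 19 to CHO rather than to the carbonate or Br/Li exchange with the C4–Br of 14 (fast carbonyl addition at −78 °C), no second addition of 19 to 22 (bulk of 19) and no epoxide from 20 and 14 (20 is added only after 14 is consumed).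

Step 13
Reactants: 23; 24 4-(tert-butyldimethylsilyloxy)styrene
Product: 25 nona-TBS miyabenol A
Conditions: Pd2(dba)3 (5 mol %), P(t-Bu)3·HBF4 (12 mol %), Cy2NMe, dioxane, 100 °C
Reagents that add atoms: none
Why: Mizoroki–Heck reaction at the only C–Br bond, with a bulky electron-rich phosphine for the ortho-hindered bromide, where syn insertion and syn β-hydride elimination should give the E-stilbene.

Step 14
Reactants: 25
Product: 26 miyabenol A
Conditions: TBAF/AcOH (1:1, 12 equiv), THF, 0 °C → rt, argon
Reagents that add atoms: none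
Why: Fluoride-induced Si–O cleavage, buffered so that no strong acid (stilbene protonation, C2–O ionisation with Friedel–Crafts ring closure) and no free phenoxide base (retro-oxa-Michael opening) acts on the product, and no stereocentre is touched.

## Compound list
1 | 1-bromo-3,5-dimethoxybenzene | COc1cc(Br)cc(OC)c1 | starting material
2 | 3,5-dimethoxybenzoyl chloride | COc1cc(cc(OC)c1)C(Cl)=O | starting material
3 | (2-bromo-4,6-dimethoxyphenyl)(3,5-dimethoxyphenyl)methanone | COc1cc(OC)c(C(=O)c2cc(OC)cc(OC)c2)c(Br)c1 | intermediate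
4 | (2-bromo-6-hydroxy-4-methoxyphenyl)(3,5-dimethoxyphenyl)methanone | COc1cc(O)c(C(=O)c2cc(OC)cc(OC)c2)c(Br)c1 | intermediate
5 | 4-methoxybenzyl chloride | COc1ccc(CCl)cc1 | starting material
6 | {2-bromo-4-methoxy-6-[(4-methoxybenzyl)oxy]phenyl}(3,5-dimethoxyphenyl)methanone | COc1ccc(COc2cc(OC)cc(Br)c2C(=O)c2cc(OC)cc(OC)c2)cc1 | intermediate
7 | hydrazone of 6 | COc1ccc(COc2cc(OC)cc(Br)c2C(=NN)c2cc(OC)cc(OC)c2)cc1 | intermediate
8 | diaryldiazomethane from 7 | COc1ccc(COc2cc(OC)cc(Br)c2C(=[N+]=[N-])c2cc(OC)cc(OC)c2)cc1 | intermediate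
9 | (2S,3R)-cis-4-bromo-3-(3,5-dimethoxyphenyl)-6-methoxy-2-(4-methoxyphenyl)-2,3-dihydrobenzofuran | Brc1cc(OC)cc2c1[C@@H](c1cc(OC)cc(OC)c1)[C@@H](c1ccc(OC)cc1)O2 | intermediate
10 | (2R,3R)-trans-4-bromo-3-(3,5-dihydroxyphenyl)-2-(4-hydroxyphenyl)-2,3-dihydrobenzofuran-6-ol | Brc1cc(O)cc2c1[C@@H](c1cc(O)cc(O)c1)[C@H](c1ccc(O)cc1)O2 | intermediate
11 | tetra-TBS ether of 10 | Brc1cc(O[Si](C)(C)C(C)(C)C)cc2c1[C@@H](c1cc(O[Si](C)(C)C(C)(C)C)cc(O[Si](C)(C)C(C)(C)C)c1)[C@H](c1ccc(O[Si](C)(C)C(C)(C)C)cc1)O2 | intermediate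
12 | 2-[(2R,3R)-4-bromo-6-hydroxy-2-(4-hydroxyphenyl)-2,3-dihydrobenzofuran-3-yl]-4,6-dihydroxybenzaldehyde | Brc1cc(O)cc2c1[C@@H](c1cc(O)cc(O)c1C=O)[C@H](c1ccc(O)cc1)O2 | intermediate
13 | tris-TBS ether of 12, free OH ortho to CHO | Brc1cc(O[Si](C)(C)C(C)(C)C)cc2c1[C@@H](c1cc(O[Si](C)(C)C(C)(C)C)cc(O)c1C=O)[C@H](c1ccc(O[Si](C)(C)C(C)(C)C)cc1)O2 | intermediate
14 | O-Boc derivative of 13 | Brc1cc(O[Si](C)(C)C(C)(C)C)cc2c1[C@@H](c1cc(O[Si](C)(C)C(C)(C)C)cc(OC(=O)OC(C)(C)C)c1C=O)[C@H](c1ccc(O[Si](C)(C)C(C)(C)C)cc1)O2 | intermediate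
15 | 4-(tert-butyldimethylsilyloxy)benzaldehyde | O=Cc1ccc(O[Si](C)(C)C(C)(C)C)cc1 | starting material
16 | [4-(tert-butyldimethylsilyloxy)phenyl]methanol | OCc1ccc(O[Si](C)(C)C(C)(C)C)cc1 | intermediate
17 | 4-(tert-butyldimethylsilyloxy)benzyl bromide | BrCc1ccc(O[Si](C)(C)C(C)(C)C)cc1 | intermediate
18 | 1-[4-(tert-butyldimethylsilyloxy)benzyl]tetrahydrothiophenium bromide | CC(C)(C)[Si](C)(C)Oc1ccc(C[S+]2CCCC2)cc1.[Br-] | intermediate
19 | C4-aryllithium from 11 | [Li]c1cc(O[Si](C)(C)C(C)(C)C)cc2c1[C@@H](c1cc(O[Si](C)(C)C(C)(C)C)cc(O[Si](C)(C)C(C)(C)C)c1)[C@H](c1ccc(O[Si](C)(C)C(C)(C)C)cc1)O2 | intermediate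
20 | tetrahydrothiophenium 4-(TBSO)benzylide | CC(C)(C)[Si](C)(C)Oc1ccc([CH-][S+]2CCCC2)cc1 | intermediate
21 | lithium carbinolate from 19 and 14 (both epimers at the carbinol carbon) | Brc1cc(O[Si](C)(C)C(C)(C)C)cc2c1[C@@H](c1cc(O[Si](C)(C)C(C)(C)C)cc(OC(=O)OC(C)(C)C)c1C(O[Li])c1cc(O[Si](C)(C)C(C)(C)C)cc3c1[C@@H](c1cc(O[Si](C)(C)C(C)(C)C)cc(O[Si](C)(C)C(C)(C)C)c1)[C@H](c1ccc(O[Si](C)(C)C(C)(C)C)cc1)O3)[C@H](c1ccc(O[Si](C)(C)C(C)(C)C)cc1)O2 | intermediate
22 | (Z)-o-quinone methide of ring B, exocyclic C3′ bearing H and ring C | Brc1cc(O[Si](C)(C)C(C)(C)C)cc2c1[C@@H](C1=CC(O[Si](C)(C)C(C)(C)C)=CC(=O)/C1=C\c1cc(O[Si](C)(C)C(C)(C)C)cc3c1[C@@H](c1cc(O[Si](C)(C)C(C)(C)C)cc(O[Si](C)(C)C(C)(C)C)c1)[C@H](c1ccc(O[Si](C)(C)C(C)(C)C)cc1)O3)[C@H](c1ccc(O[Si](C)(C)C(C)(C)C)cc1)O2 | intermediate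
23 | octa-TBS tetramer core with Br at C4 of ring A, (2R,3R,2′S,3′S,2″R,3″R) | Brc1cc(O[Si](C)(C)C(C)(C)C)cc2c1[C@@H](c1cc(O[Si](C)(C)C(C)(C)C)cc3c1[C@H](c1cc(O[Si](C)(C)C(C)(C)C)cc4c1[C@@H](c1cc(O[Si](C)(C)C(C)(C)C)cc(O[Si](C)(C)C(C)(C)C)c1)[C@H](c1ccc(O[Si](C)(C)C(C)(C)C)cc1)O4)[C@@H](c1ccc(O[Si](C)(C)C(C)(C)C)cc1)O3)[C@H](c1ccc(O[Si](C)(C)C(C)(C)C)cc1)O2 | intermediate
24 | 4-(tert-butyldimethylsilyloxy)styrene | C=Cc1ccc(O[Si](C)(C)C(C)(C)C)cc1 | starting material
25 | nona-TBS miyabenol A | CC(C)(C)[Si](C)(C)Oc1ccc(/C=C/c2cc(O[Si](C)(C)C(C)(C)C)cc3c2[C@@H](c2cc(O[Si](C)(C)C(C)(C)C)cc4c2[C@H](c2cc(O[Si](C)(C)C(C)(C)C)cc5c2[C@@H](c2cc(O[Si](C)(C)C(C)(C)C)cc(O[Si](C)(C)C(C)(C)C)c2)[C@H](c2ccc(O[Si](C)(C)C(C)(C)C)cc2)O5)[C@@H](c2ccc(O[Si](C)(C)C(C)(C)C)cc2)O4)[C@H](c2ccc(O[Si](C)(C)C(C)(C)C)cc2)O3)cc1 | intermediate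
26 | miyabenol A | Oc1ccc(/C=C/c2cc(O)cc3c2[C@@H](c2cc(O)cc4c2[C@H](c2cc(O)cc5c2[C@@H](c2cc(O)cc(O)c2)[C@H](c2ccc(O)cc2)O5)[C@@H](c2ccc(O)cc2)O4)[C@H](c2ccc(O)cc2)O3)cc1 | target

## Step count and risks
Total step count: 14.
Longest linear sequence: 11 (steps 1–5, 7–9, 12–14).

**Step 12 (Proposed new method).**
- What may go wrong: the semi-stabilised ylide may be lost by proton transfer, [2,3]-rearrangement or dealkylation by bromide before the hindered o-quinone methide has formed. The quinone methide would then be consumed by oligomerisation. Facial selectivity at C3′ may also be low.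
- Where the fallback runs: it sets out from 11, 14 and crude bromide 17, and it returns at 23.
- Making the replacement nucleophile: 17 is treated with sodium benzenesulfinate (DMF, rt) to give 4-(tert-butyldimethylsilyloxy)benzyl phenyl sulfone F1. Its lithio derivative (n-BuLi, THF, −78 °C) is a carbanion that persists up to room temperature.
- Conjugate addition: the lithio sulfone replaces the ylide in the same aryllithium/O-Boc-aldehyde sequence and should add to 22 to give the phenol sulfone F2. This is conjugate addition of a sulfonyl carbanion to an o-quinone methide.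
- Ring closure: in a separate operation BF3·OEt2 (CH2Cl2, −40 °C) ionises the p-silyloxybenzylic C–S bond, and the neighbouring phenol closes the ring trans to give 23. The sulfone thus acts first as a nucleophilic and then as an electrophilic one-carbon unit.

**Step 3.**
- What may go wrong: the condensation may stall because both faces of the carbonyl group are shielded by Br and the benzyloxy group. Forcing conditions may begin to cleave the benzyl ether.
- Where the fallback runs: it leaves the carbene logic, sets out from 6 and returns at 10.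
- Cyclocondensation: a strong non-nucleophilic base (phosphazene P4-t-Bu, benzene, reflux) deprotonates the OCH2Ar group. Intramolecular addition to the ketone and loss of water should give 4-bromo-3-(3,5-dimethoxyphenyl)-6-methoxy-2-(4-methoxyphenyl)benzofuran F3.
- Reduction and resolution: ionic hydrogenation (Et3SiH, TFA, CH2Cl2) should give the 2,3-trans dihydrobenzofuran as the racemate. HPLC on a chiral stationary phase delivers the (2R,3R)-tetramethyl ether F4.
- Return: BBr3 under the conditions of step 5 converts F4 into 10.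

**Step 7.**
- What may go wrong: site selectivity of the formylation may be poor (attack on ring A, or between the two OH groups of ring B). The acidic medium may also start intermolecular alkylation of the polyphenol.
- Where the fallback runs: it sets out from 9 and returns at 12.
- Formylation at the methyl ether stage: the carbon is introduced by Rieche formylation (Cl2CHOMe, TiCl4, CH2Cl2, −78 → 0 °C). A 3,5-dimethoxyphenyl ring reacts para to one OMe next to the alkyl group, the position between the two OMe groups is shielded, and ring A is deactivated by bromine. This should give 2-[(2S,3R)-4-bromo-6-methoxy-2-(4-methoxyphenyl)-2,3-dihydrobenzofuran-3-yl]-4,6-dimethoxybenzaldehyde F5.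
- Return: BBr3 as in step 5 then removes the four methyl groups and epimerises C2 to give 12.

## Further compounds
F1 | step 12 | 4-(tert-butyldimethylsilyloxy)benzyl phenyl sulfone | O=S(=O)(Cc1ccc(O[Si](C)(C)C(C)(C)C)cc1)c1ccccc1
F2 | step 12 | phenol sulfone, C3′ as in 23, mixture at the sulfonyl-bearing carbon | Brc1cc(O[Si](C)(C)C(C)(C)C)cc2c1[C@@H](c1cc(O[Si](C)(C)C(C)(C)C)cc(O)c1[C@H](c1cc(O[Si](C)(C)C(C)(C)C)cc3c1[C@@H](c1cc(O[Si](C)(C)C(C)(C)C)cc(O[Si](C)(C)C(C)(C)C)c1)[C@H](c1ccc(O[Si](C)(C)C(C)(C)C)cc1)O3)C(c1ccc(O[Si](C)(C)C(C)(C)C)cc1)S(=O)(=O)c1ccccc1)[C@H](c1ccc(O[Si](C)(C)C(C)(C)C)cc1)O2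
F3 | step 3 | 4-bromo-3-(3,5-dimethoxyphenyl)-6-methoxy-2-(4-methoxyphenyl)benzofuran | COc1ccc(cc1)-c1oc2cc(OC)cc(Br)c2c1-c1cc(OC)cc(OC)c1
F4 | step 3 | (2R,3R)-trans-4-bromo-3-(3,5-dimethoxyphenyl)-6-methoxy-2-(4-methoxyphenyl)-2,3-dihydrobenzofuran | Brc1cc(OC)cc2c1[C@@H](c1cc(OC)cc(OC)c1)[C@H](c1ccc(OC)cc1)O2
F5 | step 7 | 2-[(2S,3R)-4-bromo-6-methoxy-2-(4-methoxyphenyl)-2,3-dihydrobenzofuran-3-yl]-4,6-dimethoxybenzaldehyde | Brc1cc(OC)cc2c1[C@@H](c1cc(OC)cc(OC)c1C=O)[C@@H](c1ccc(OC)cc1)O2
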